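## Structural features

The target is methyl shikimate with all three hydroxyls acylated. It has one cyclohex-1-ene ring: C1 carries the methoxycarbonyl group, C2 is the vinylic CH, C3, C4 and C5 are three contiguous oxygen-bearing stereocentres (3R,4S,5R), and C6 is a methylene group. O3 carries an acetyl group; O4 and O5 each carry an (R)-2-methylbutanoyl group, so two more stereocentres sit α to ester carbonyls in the side chains. In the ring O3 and O4 are cis, and O4 and O5 are trans. The fragile points are:
- the allylic C3 acetate, which is γ to the enoate and can ionise or be lost with aromatisation;
- the tendency of any acyl group to migrate to a free neighbouring hydroxyl;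
- the α-centres of the two 2-methylbutanoates, whose epimers (methyl against ethyl) could hardly be separated.

The carbocycle itself is simple. The real difficulty is to place three esters of two kinds on three neighbouring secondary oxygens without a chain of protecting-group steps, and to control the stereotriad while doing so. The key step exploits three facts: C3 and C4 are adjacent carbinol carbons of the ring, C3 is also the γ-carbon of the C1=C2 enoate, and the O3/O4 pair is already differentiated as acetate and 2-methylbutanoate. A C4 aldehyde and a C3 acylal can therefore be joined with reversed polarity at C3, which closes the ring and delivers O3 as its acetate and O4 as the only free hydroxyl.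

## Logic of the disconnections

**12 ⇒ 11 + 4.** The ester C–O bond at O4 is cut. Of the three acyl groups this is the only one the ring closure cannot bring along, and removing it exposes exactly the hydroxyl that the ring closure creates. The target is thereby reduced to the direct product of the key step with no protecting-group step in between. The forward step must acylate a hindered secondary hydroxyl flanked by two esters without acyl migration and without epimerising the α-centre of 4.

**11 ⇒ 9 (through 10).** The ring bond C3–C4 is cut. Both carbons are at the carbinol level, C3 is allylic and γ to the ester, and the diol is already mono-acetylated. The cut opens the ring to an acyclic chain and removes two of the three ring stereocentres, leaving C4 as an aldehyde and C3 as a gem-diacetate, which are two carbons of the same oxidation level. The forward step must reverse the polarity of C3, react through C3 and not C1, set C3 and C4 relative to C5, and do so without touching the epimerisable α-acyloxy aldehyde or the allylic acetate of the product.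

**9 ⇒ 7 (through 8).** The C4 formyl group is traced back to a terminal dioxolane, which means adding back one carbon across a glycol C–C bond. The free aldehyde is too sensitive to carry through earlier steps, and the dioxolane is the residue of the chiral aldehyde that controls C5. The gain is a robust, storable precursor. The forward step must unmask and cleave the glycol under conditions that spare the acylal and give the transient diol monoester 8 no time for acyl migration; hydrolysis and cleavage are therefore merged into one operation.

**7 ⇒ 5 + 6.** The C1=C2 double bond is cut in the metathesis sense. This removes the whole C2–C3 acylal unit as the commercial 6 and leaves 5 with only a terminal methylidene group. The forward step is a cross-metathesis on a 1,1-disubstituted, electron-poor alkene and should give the (2E) isomer. The geometry is not critical, because the C1–C2 bond becomes rotatable in 10.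

**5 ⇒ 3 + 4.** The ester C–O bond at O5 is cut. This ester is both a final substituent and the protecting group that prevents the γ-hydroxy ester from lactonising. The forward step must esterify faster than the lactone forms and must not epimerise 4.

**3 ⇒ 1 + 2.** The C5–C6 bond is cut at the homoallylic alcohol. C1, C6 and the ester come from 2, and the aldehyde carbon of 1 becomes C5, leaving two commercial materials. The forward step must add anti to the dioxolane oxygen, and the minor syn isomer must be removed, because the stereocentre of 1 is excised later and C5 then stands alone.

## Other disconnections considered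

**Alternative 1:** The ring would be opened at C1–C2 and C5–C6, leading back to furan A1 and the acrylimide A2. In the forward sense the two would combine in an endo-selective Diels–Alder reaction catalysed by the divalent copper bis(oxazoline) complex [Cu(t-Bu-box)](SbF6)2. The product is the oxanorbornene A3, in which the carbocycle is complete and the bridging oxygen is the future O5, with its configuration fixed by the catalyst.
- In its favour: the cycloaddition is a known, catalytic, enantioselective reaction type. After exchange of the imide for the methyl ester, base-induced β-elimination would open the oxygen bridge to the C5 carbinol and leave a C3=C4 alkene. Dihydroxylation of that alkene with OsO4 from the face opposite O5 would set C3 and C4 by substrate control.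
- Against it here: the furan cycloaddition is reversible and needs care over the endo/exo ratio, and the auxiliary must be exchanged. Decisively, O3 and O4 arrive as an undifferentiated cis-diol, so the O3 acetate and the O4 2-methylbutanoate would need a regioselective acylation or an orthoester detour.
- Comparison: on stereochemical reliability and on precedent this plan is the better one, since none of its steps is new. About seven steps would follow A3 (imide exchange, bridge opening, acylation of O5, dihydroxylation, two steps for the diol), against six in all for the chosen plan. The chosen plan is better on functional-group differentiation and step count and worse on the certainty of its key step.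

**Alternative 2:** Cuts at C2–C3 and C1–C6 lead to the silyloxydiene A4 and the nitroacrylate A5. A Diels–Alder reaction under a chiral cationic oxazaborolidine Lewis acid (the o-tolylboron species derived from diphenylprolinol, activated by HNTf2) would give the cyclohexene A6. The nitro group, as the stronger acceptor, directs the oxygenated diene terminus to its own carbon. This places the C3 oxygen 1,3 to the ester, the reverse of what an acrylate alone would give. The nitro group is later expelled as nitrous acid to create the C1=C2 double bond.
- In its favour: the C3 oxygen enters already distinguished as a silyl ether. A Prévost reaction of the C4=C5 alkene with iodine and the silver salt of 4 could install both remaining esters trans to each other in one operation. With cycloaddition, Prévost reaction, elimination and a silyl-to-acetyl exchange, the sequence would be five or six steps.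
- Against it: enantiocontrol of a nitroacrylate by an oxazaborolidinium ion is not assured, because the uncatalysed cycloaddition of so reactive a dienophile is fast and the catalyst may bind at the ester or at the nitro group. The Prévost step must select both the alkene face anti to the silyloxy group and the site at which the intermediate dioxolanylium ion is opened. The silyl-to-acetyl exchange at O3 next to a cis ester invites acyl migration.
- Comparison: this plan sets C3 by catalyst and C4/C5 by substrate; the chosen plan takes C5 from a chiral aldehyde and sets C3 and C4 in the ring closure. On step economy the alternative is equal or slightly better, and on differentiation of O3 from O4/O5 it is equal. It carries two further selectivity questions beyond its unproven cycloaddition, so its overall risk is judged higher.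

**Alternative 3:** The ring would be cut at the C1=C2 double bond, leading to the sugar-derived lactol phosphonate A7. NaOMe would open the lactol to its aldehyde, and the phosphonate carbanion would close the ring by an intramolecular Horner–Wadsworth–Emmons olefination to give the acetonide-protected cyclohexenol A8.
- In its favour: C3, C4 and C5 are all taken from the sugar, so no stereocentre has to be created. The olefination is a dependable reaction type. In A8 the C5 hydroxyl is free while O3 and O4 are tied in the acetonide, so the C5 ester can be placed without ambiguity.
- Against it: A7 needs a long preparation from a hexose (chain shortening, activation of C5, alkylation of a phosphonoacetate, release of the anomeric centre). After A8 the O5 ester, the removal of the acetonide and the differentiation of the cis-3,4-diol still lie ahead, so well over ten steps result.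
- Comparison: on stereochemical security this plan is clearly the better one. As in alternative 1, the diol emerges undifferentiated, which is what the chosen ring closure avoids. The chosen plan is much shorter and better matched to the ester pattern, at the price of a key step whose stereochemical course is predicted and not assured.

Key step: step 5

Remark: the ring of the target is read as (3R,4S,5R) and both side chains as (R)-2-methylbutanoyl; aldehyde 1 is taken as the commercial (S)-enantiomer and is distilled directly before use, because it oligomerises and racemises on storage.

## Route

Step 1
Reactants: 1 (S)-glyceraldehyde acetonide [(4S)-2,2-dimethyl-1,3-dioxolane-4-carbaldehyde]; 2 methyl 2-(bromomethyl)prop-2-enoate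
Product: 3 methyl (4R)-4-[(4S)-2,2-dimethyl-1,3-dioxolan-4-yl]-4-hydroxy-2-methylidenebutanoate
Conditions: In powder (1.2 equiv), THF–H2O 1:1, rt; chromatography
Reagents that add atoms: none
Why: Barbier-type indium-mediated allylation in aqueous THF; the allylindium should add anti to the dioxolane C–O bond (Felkin–Anh, no chelation), making the (4R)-carbinol, the future C5, the major isomer. The minor syn isomer is removed by chromatography, and the neutral medium keeps the γ-hydroxy ester from lactonising.

Step 2
Reactants: 3 methyl (4R)-4-[(4S)-2,2-dimethyl-1,3-dioxolan-4-yl]-4-hydroxy-2-methylidenebutanoate; 4 (2R)-2-methylbutanoic acid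
Product: 5 methyl (4R)-4-[(4S)-2,2-dimethyl-1,3-dioxolan-4-yl]-2-methylidene-4-{[(2R)-2-methylbutanoyl]oxy}butanoate
Conditions: DCC (1.3 equiv), DMAP (0.1 equiv), CH2Cl2, 0 °C to rt
Reagents that add atoms: none
Why: Steglich esterification with retention at the carbinol carbon; catalytic DMAP at low temperature should acylate the secondary hydroxyl before it can lactonise onto the methyl ester and should not epimerise the α-centre of 4.

Step 3
Reactants: 5 methyl (4R)-4-[(4S)-2,2-dimethyl-1,3-dioxolan-4-yl]-2-methylidene-4-{[(2R)-2-methylbutanoyl]oxy}butanoate; 6 prop-2-ene-1,1-diyl diacetate
Product: 7 methyl (2E)-4,4-diacetoxy-2-[(2R)-2-[(4S)-2,2-dimethyl-1,3-dioxolan-4-yl]-2-{[(2R)-2-methylbutanoyl]oxy}ethyl]but-2-enoate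
Conditions: 6 (5 equiv), second-generation Hoveyda–Grubbs catalyst (2 × 5 mol %), CH2Cl2, 40 °C, argon purge
Reagents that add atoms: none
Why: Olefin cross-metathesis; the 1,1-disubstituted acrylate cannot homodimerise, so an excess of 6 should drive exchange of its methylidene group for the CH–CH(OAc)2 unit. The trisubstituted enoate should form as the more stable (2E) isomer with the acylal carbon trans to the ester; dioxolane, esters and acylal are inert to the ruthenium carbene.

Step 4
Reactants: 7 methyl (2E)-4,4-diacetoxy-2-[(2R)-2-[(4S)-2,2-dimethyl-1,3-dioxolan-4-yl]-2-{[(2R)-2-methylbutanoyl]oxy}ethyl]but-2-enoate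
Product: 9 methyl (2E)-4,4-diacetoxy-2-[(2R)-2-{[(2R)-2-methylbutanoyl]oxy}-3-oxopropyl]but-2-enoate, via diol 8 (not isolated)
Conditions: H5IO6 (1.5 equiv), EtOAc, 0 °C to rt; filtration through NaHCO3/Na2SO4, azeotropic drying (toluene), used at once
Reagents that add atoms: none
Why: One-pot hydrolysis of the terminal dioxolane and periodate glycol cleavage; H5IO6 supplies the acid and water that open the acetonide and cleaves diol 8 as soon as it forms, so the diol monoester has no time for acyl migration. The acylal tolerates this mild acid, and the non-basic work-up should leave the C5 centre next to the new aldehyde intact.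

Step 5
Reactants: 9 methyl (2E)-4,4-diacetoxy-2-[(2R)-2-{[(2R)-2-methylbutanoyl]oxy}-3-oxopropyl]but-2-enoate
Product: 11 methyl (3R,4S,5R)-3-acetoxy-4-hydroxy-5-{[(2R)-2-methylbutanoyl]oxy}cyclohex-1-ene-1-carboxylate, via γ-acetoxyallylindium species 10 (not isolated)
Conditions: Pd(PPh3)4 (5 mol %), InI (1.2 equiv), THF (0.01 M, slow addition of 9), rt; then pH 7 phosphate buffer, 0 °C
Reagents that add atoms: none
Why: Proposed new method: zerovalent palladium should ionise one acetate of the acylal of 9 to a 1-acetoxy-π-allylpalladium complex spanning C3–C2–C1, which InI reduces by transmetalation to the allylindium 10 of trivalent indium, best written with the metal at C1 (or on the ester oxygen as a dienolate) and the nucleophilic γ-carbon at C3; C3 then adds to the C4 aldehyde and buffered work-up releases 11. The closest known reaction types are the Pd(PPh3)4/InI umpolung allylation of aldehydes with simple allylic acetates, the indium-mediated acetoxyallylation of aldehydes with 3-bromopropenyl acetate, and iridium-catalysed transfer-hydrogenative acyloxyallylations with allylic gem-dicarboxylates; none has been run as a palladium/indium ring closure of an acylal onto a tethered aldehyde. The ring closes by a 6-exo-trig attack on the carbonyl group (6-endo with respect to the C2=C3 enol acetate); bonding through C1 would give a cyclobutane, so the tether enforces the regiochemistry and leaves the double bond at C1–C2 in conjugation with the ester. C4 should be set in a chair-like transition state in which the C5 ester is equatorial and antiperiplanar to the forming bond (Anh arrangement) and the indium-bound aldehyde oxygen is also equatorial, which gives the 4,5-trans relation. C3 should be set by the geometry of the enol acetate terminus: the Z form, with acetoxy cis to C1, places that group pseudoaxial in the closing ring and so cis to O4, and it is the form in which the acetate carbonyl can share an indium centre with the aldehyde oxygen. The step also needs ionisation of the gem-diacetate in preference to the allylic acetate of 11 and no epimerisation of the α-acyloxy aldehyde; the faster ionisation of acylals, the near-stoichiometric charge of InI and the neutral medium should secure both. The (2E) geometry of 9 holds C3 and C6 cis and pre-organises the closure, and rotation about C1–C2 in 10 would allow any minor alkene isomer to close as well.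

Step 6
Reactants: 11 methyl (3R,4S,5R)-3-acetoxy-4-hydroxy-5-{[(2R)-2-methylbutanoyl]oxy}cyclohex-1-ene-1-carboxylate; 4 (2R)-2-methylbutanoic acid
Product: 12 methyl (3R,4S,5R)-3-acetoxy-4,5-bis{[(2R)-2-methylbutanoyl]oxy}cyclohex-1-ene-1-carboxylate
Conditions: 4 (2 equiv), DCC (2 equiv), DMAP (0.2 equiv), CH2Cl2, 0 °C to rt
Reagents that add atoms: none
Why: Steglich esterification of the C4 hydroxyl; no stereocentre is formed. The acylpyridinium intermediate should acylate the equatorial hydroxyl faster than the cis acetate can migrate, and the nearly neutral medium should leave the allylic acetate and the α-centres of the acyl groups untouched.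

## Compound list

1 | (S)-glyceraldehyde acetonide, (4S)-2,2-dimethyl-1,3-dioxolane-4-carbaldehyde | O=C[C@@H]1COC(C)(C)O1 | starting material
2 | methyl 2-(bromomethyl)prop-2-enoate | C=C(CBr)C(=O)OC | starting material
3 | methyl (4R)-4-[(4S)-2,2-dimethyl-1,3-dioxolan-4-yl]-4-hydroxy-2-methylidenebutanoate | C=C(C(=O)OC)C[C@@H](O)[C@@H]1COC(C)(C)O1 | intermediate
4 | (2R)-2-methylbutanoic acid | CC[C@@H](C)C(=O)O | starting material
5 | methyl (4R)-4-[(4S)-2,2-dimethyl-1,3-dioxolan-4-yl]-2-methylidene-4-{[(2R)-2-methylbutanoyl]oxy}butanoate | C=C(C(=O)OC)C[C@@H](OC(=O)[C@H](C)CC)[C@@H]1COC(C)(C)O1 | intermediate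
6 | prop-2-ene-1,1-diyl diacetate | CC(=O)OC(OC(C)=O)C=C | starting material
7 | methyl (2E)-4,4-diacetoxy-2-[(2R)-2-[(4S)-2,2-dimethyl-1,3-dioxolan-4-yl]-2-{[(2R)-2-methylbutanoyl]oxy}ethyl]but-2-enoate | CC(=O)OC(OC(C)=O)/C=C(C(=O)OC)\C[C@@H](OC(=O)[C@H](C)CC)[C@@H]1COC(C)(C)O1 | intermediate
8 | methyl (2E)-4,4-diacetoxy-2-[(2R,3S)-3,4-dihydroxy-2-{[(2R)-2-methylbutanoyl]oxy}butyl]but-2-enoate | CC(=O)OC(OC(C)=O)/C=C(C(=O)OC)\C[C@@H](OC(=O)[C@H](C)CC)[C@@H](O)CO | intermediate (not isolated)
9 | methyl (2E)-4,4-diacetoxy-2-[(2R)-2-{[(2R)-2-methylbutanoyl]oxy}-3-oxopropyl]but-2-enoate | CC(=O)OC(OC(C)=O)/C=C(C(=O)OC)\C[C@H](C=O)OC(=O)[C@H](C)CC | intermediate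
10 | methyl (3Z)-4-acetoxy-2-[acetoxy(iodo)indiganyl]-2-[(2R)-2-{[(2R)-2-methylbutanoyl]oxy}-3-oxopropyl]but-3-enoate (C1-bound γ-acetoxyallyl species of trivalent indium, one of its metallotropic forms; configuration at the metal-bearing carbon undefined) | COC(=O)C(/C=C\OC(C)=O)(C[C@H](C=O)OC(=O)[C@H](C)CC)[In](I)OC(C)=O | intermediate (not isolated)
11 | methyl (3R,4S,5R)-3-acetoxy-4-hydroxy-5-{[(2R)-2-methylbutanoyl]oxy}cyclohex-1-ene-1-carboxylate | O[C@@H]1[C@H](OC(C)=O)C=C(C(=O)OC)C[C@H]1OC(=O)[C@H](C)CC | intermediate
12 | methyl (3R,4S,5R)-3-acetoxy-4,5-bis{[(2R)-2-methylbutanoyl]oxy}cyclohex-1-ene-1-carboxylate | CC[C@@H](C)C(=O)O[C@@H]1[C@H](OC(C)=O)C=C(C(=O)OC)C[C@H]1OC(=O)[C@H](C)CC | target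

## Step count and least certain steps

Total: 6 steps. Longest linear sequence: 6 steps (1 to 12).

**Step 5 (key step, new method).** Three things are most likely to go wrong. The allylindium may be protonated before it closes, which amounts to simple reduction of the acylal. The allylic acetate of the product may be ionised a second time and lost by reductive elimination toward a cyclohexadiene. The closure may take the wrong facial sense at C3 or C4, because neither the enol acetate geometry nor the open or closed nature of the transition state is established for this substrate class. The fallback uses only known reactions and gives up the de novo ring construction; it sets out from 4 together with commercial methyl shikimate F1 and returns to the route at 11. Methyl shikimate F1 would be treated with trimethyl orthoacetate and catalytic camphorsulfonic acid to give the cyclic 3,4-orthoacetate F2, since only the cis-diol can bridge. The free C5 hydroxyl of F2 would be esterified with 4 (DCC, catalytic DMAP) to give the orthoester ester F3. Brief hydrolysis of F3 in aqueous acetic acid should open the orthoester to the ester on the pseudoaxial oxygen, O3, which is 11.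

**Step 3.** Metathesis at the 1,1-disubstituted, electron-poor alkene is likely to be slow, so catalyst decay, self-metathesis of 6 and double-bond migration may overtake the productive exchange. The fallback sets out from 5 and returns at 7, replacing metathesis by carbonyl olefination. Ozonolysis of 5 (O3, CH2Cl2, −78 °C, then Me2S) would give the α-keto ester F4. Wittig reaction of F4 with (triphenylphosphoranylidene)acetaldehyde in warm toluene would give the enal F5. Ac2O with a mild Lewis acid such as LiBF4 would convert the formyl group of F5 into the gem-diacetate 7, with a watch kept on the acetonide.

**Step 4.** Three processes threaten this step: acyl migration in the transient diol, acid-promoted loss of an acetate from the acylal, and hydration or epimerisation of the α-acyloxy aldehyde during isolation. The fallback sets out from 5 and returns at 9, so that the acylal never meets the acidic oxidant. Treatment of 5 with H5IO6 in EtOAc would give, through the diol F6, the aldehyde F7. Cross-metathesis of the aldehyde F7 with 6 under the conditions of step 3 would then give 9 directly.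

**Step 6.** The hydroxyl lies between two esters, so acylation may be slow enough for base-assisted migration of the cis acetate from O3 to O4 or for rearrangement of the activated acid to its N-acylurea. The fallback sets out from 11 and 4 and returns at 12, changing from nucleophilic base catalysis to Lewis-acid catalysis. Acid 4 (2 equiv) and DCC (1 equiv) would give the anhydride F8. The anhydride F8 would acylate 11 in MeCN at −20 °C under catalytic Sc(OTf)3, with no base present.

**Step 1.** Facial selectivity in the addition to the α-alkoxy aldehyde may be only moderate, since some chelation by indium in water would favour the syn isomer; the product may also lactonise. The fallback sets out from 1 and 2 and returns at 5, making both diastereomers useful. The syn alcohol F9, separated from 3, would be esterified with 4 under Mitsunobu conditions (PPh3, diisopropyl azodicarboxylate, THF, 0 °C), which inverts the carbinol centre and gives 5.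

## Further compounds

F1 | step 5 | methyl (3R,4S,5R)-3,4,5-trihydroxycyclohex-1-ene-1-carboxylate (methyl shikimate) | O[C@@H]1[C@H](O)C=C(C(=O)OC)C[C@H]1O
F2 | step 5 | methyl (3aR,7R,7aS)-7-hydroxy-2-methoxy-2-methyl-3a,6,7,7a-tetrahydro-1,3-benzodioxole-5-carboxylate (either configuration at the orthoester carbon) | COC(=O)C1=C[C@H]2OC(C)(OC)O[C@H]2[C@H](O)C1
F3 | step 5 | methyl (3aR,7R,7aS)-2-methoxy-2-methyl-7-{[(2R)-2-methylbutanoyl]oxy}-3a,6,7,7a-tetrahydro-1,3-benzodioxole-5-carboxylate | COC(=O)C1=C[C@H]2OC(C)(OC)O[C@H]2[C@H](OC(=O)[C@H](C)CC)C1
F4 | step 3 | methyl (4R)-4-[(4S)-2,2-dimethyl-1,3-dioxolan-4-yl]-4-{[(2R)-2-methylbutanoyl]oxy}-2-oxobutanoate | COC(=O)C(=O)C[C@@H](OC(=O)[C@H](C)CC)[C@@H]1COC(C)(C)O1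
F5 | step 3 | methyl (2E)-2-[(2R)-2-[(4S)-2,2-dimethyl-1,3-dioxolan-4-yl]-2-{[(2R)-2-methylbutanoyl]oxy}ethyl]-4-oxobut-2-enoate | O=C/C=C(C(=O)OC)\C[C@@H](OC(=O)[C@H](C)CC)[C@@H]1COC(C)(C)O1
F6 | step 4 | methyl (4R,5S)-5,6-dihydroxy-2-methylidene-4-{[(2R)-2-methylbutanoyl]oxy}hexanoate | C=C(C(=O)OC)C[C@@H](OC(=O)[C@H](C)CC)[C@@H](O)CO
F7 | step 4 | methyl (4R)-2-methylidene-4-{[(2R)-2-methylbutanoyl]oxy}-5-oxopentanoate | C=C(C(=O)OC)C[C@H](C=O)OC(=O)[C@H](C)CC
F8 | step 6 | (2R)-2-methylbutanoic anhydride | CC[C@@H](C)C(=O)OC(=O)[C@H](C)CC
F9 | step 1 | methyl (4S)-4-[(4S)-2,2-dimethyl-1,3-dioxolan-4-yl]-4-hydroxy-2-methylidenebutanoate | C=C(C(=O)OC)C[C@H](O)[C@@H]1COC(C)(C)O1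
A1 | alternative 1 | furan | c1ccoc1
A2 | alternative 1 | 3-(prop-2-enoyl)-1,3-oxazolidin-2-one | C=CC(=O)N1CCOC1=O
A3 | alternative 1 | 3-[(1R,2R,4R)-7-oxabicyclo[2.2.1]hept-5-ene-2-carbonyl]-1,3-oxazolidin-2-one (endo adduct) | O=C(N1CCOC1=O)[C@@H]2C[C@@H]3C=C[C@H]2O3
A4 | alternative 2 | (E)-1-(tert-butyldimethylsilyloxy)buta-1,3-diene | CC(C)(C)[Si](C)(C)O/C=C/C=C
A5 | alternative 2 | methyl (E)-3-nitroprop-2-enoate | COC(=O)/C=C/[N+](=O)[O-]
A6 | alternative 2 | methyl (1S,2R,3S)-3-[(tert-butyldimethylsilyl)oxy]-2-nitrocyclohex-4-ene-1-carboxylate | CC(C)(C)[Si](C)(C)O[C@H]1C=CC[C@H](C(=O)OC)[C@H]1[N+](=O)[O-]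
A7 | alternative 3 | 5-deoxy-5-[(dimethoxyphosphoryl)(methoxycarbonyl)methyl]-2,3-O-isopropylidene-D-lyxofuranose (lactol, undefined at the anomeric and phosphonate carbons) | COC(=O)C(P(=O)(OC)OC)C[C@H]1OC(O)[C@H]2OC(C)(C)O[C@@H]12
A8 | alternative 3 | methyl (3aR,7R,7aS)-7-hydroxy-2,2-dimethyl-3a,6,7,7a-tetrahydro-1,3-benzodioxole-5-carboxylate | COC(=O)C1=C[C@H]2OC(C)(C)O[C@H]2[C@H](O)C1
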